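**Retrosynthetic overview**

1. Numbering used: ring A (five-membered) is C1(Me)–C2–C3–C4(OH)(iPr)–C5(H); ring B (seven-membered) is C1–C5–C6(OAr)–C7–C8(Me)=C9–C10(OAng). β is the face of the C1 methyl, so C4–O and C10–O are β, H5 and C6–O are α.
2. Structural feature: C10 bears oxygen and hangs on the fully substituted C1, the methyl-bearing C8 lies two bonds from it along ring B, and C7 is flanked by the oxygenated C6 on C5. Ring B is therefore cut at C7–C8: a 2-methylcyclopropanol built on C10 (ring carbons C10, C9, C8) is opened oxidatively to the C8 radical, which attacks C7 of a C6 silyl enol ether and leaves the 6,10-dione.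
3. Ring A comes intact from 3-methylcyclopent-2-en-1-one. C1 is set by copper-catalysed conjugate addition of a 2-furyl group (masked C10 carboxyl, larger than methyl), C5 by aldol trapping with acetaldehyde (C6, C7) anti to the furyl group, and C4 by isopropylcerium addition anti to the C5 arm.
4. The furan is degraded to the methyl ester, the C6 ketone is converted to its silyl enol ether, and a Kulinkovich reaction with propylmagnesium bromide installs the cyclopropanol last. Ring order: A first, then B.
5. After ring closure: hydroxyl-directed reduction at C6, aroylation, Saegusa–Ito oxidation to the C8=C9 enone, Luche reduction at C10, angeloylation, desilylation.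

Key step: step 8

Remark: the sense of induction of the copper–phosphinamine catalyst in step 1 is not derived here; the ligand enantiomer that gives the (3S) centre of 7 is used.
Remark: 4-(tert-butyldimethylsilyloxy)benzoic acid 18 is taken as a purchased building block. The C6 carbinol epimers of 7–10, the two cis-cyclopropanol isomers of 14 and the C8 epimers of 15–21 are carried as mixtures; one isomer is drawn.

**Route**

Step 1
Reactants: 1 3-methylcyclopent-2-en-1-one; 2 furan; 3 acetaldehyde
Product: 7 (2S,3S)-3-(furan-2-yl)-2-(1-hydroxyethyl)-3-methylcyclopentan-1-one, via 2-furyllithium 4 (not isolated), via dimethyl(furan-2-yl)aluminium 5 (not isolated), via aluminium enolate 6 (not isolated)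
Conditions: 2, n-BuLi, THF, 0 °C; Me2AlCl, −78 → 0 °C; then 1, Cu(O2CC4H3S) (10 mol %), Ph2PN[(R)-CH(CH3)(2-naphthyl)]2 (11 mol %), Et2O, −30 °C; then 3 (5 equiv), −78 °C; aq. KNaC4H4O6
Reagents that add atoms: none
Why: Copper-catalysed asymmetric conjugate addition of a (hetero)aryl dimethylalane to a β-substituted cyclic enone should set the quaternary C1 under catalyst control (the furyl group transfers in preference to methyl), and the regiodefined aluminium enolate should then undergo the aldol reaction with acetaldehyde on the face anti to the planar, sp2-branched furyl group, which shields more than the C1 methyl, so that the C6 arm on C5 ends up cis to the methyl; the C6 carbinol centre is not controlled and is removed in step 4.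

Step 2
Reactants: 7
Product: 9 methyl (1S,2S)-2-(1-hydroxyethyl)-1-methyl-3-oxocyclopentane-1-carboxylate, via carboxylic acid 8 (not isolated)
Conditions: O3, CH2Cl2/MeOH, −78 °C; Me2S; extractive work-up; then Me3SiCHN2, MeOH/toluene, 0 °C
Reagents that add atoms: ozone, [O-][O+]=O; (trimethylsilyl)diazomethane, C[Si](C)(C)C=[N+]=[N-]
Why: Ozonolysis of a 2-substituted furan cleaves both ring double bonds and leaves the attached ring carbon (C10) as the carboxylic acid, which is methylated with the diazoalkane under neutral conditions so that the base-sensitive β-hydroxy ketone and the C5 centre are not disturbed.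

Step 3
Reactants: 9
Product: 10 methyl (1S,2S,3R)-3-hydroxy-2-(1-hydroxyethyl)-1-methyl-3-(propan-2-yl)cyclopentane-1-carboxylate
Conditions: iPrMgCl (4 equiv), CeCl3 (4 equiv), THF, −78 °C
Reagents that add atoms: isopropylmagnesium chloride, CC(C)[Mg]Cl
Why: Organocerium 1,2-addition to the hindered, enolisable ketone (the neopentyl-type ester is left alone at −78 °C) should occur on the ring face anti to the adjacent C5 arm, which places the new C4 hydroxyl cis to that arm and to the C1 methyl; any isomer with the hydroxyl cis to the ester would lactonise and be separated.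

Step 4
Reactants: 10
Product: 11 methyl (1S,2R,3R)-2-acetyl-3-hydroxy-1-methyl-3-(propan-2-yl)cyclopentane-1-carboxylate
Conditions: Dess–Martin periodinane, NaHCO3, CH2Cl2, 0 °C → rt
Reagents that add atoms: none
Why: Dess–Martin oxidation converts the secondary C6 carbinol into the methyl ketone and cannot touch the tertiary C4 alcohol, and the buffered, non-basic medium avoids retro-aldol cleavage while the acetyl group stays on its favoured face, trans to isopropyl and ester.

Step 5
Reactants: 11
Product: 12 methyl (1S,2R,3R)-2-acetyl-1-methyl-3-(propan-2-yl)-3-(triethylsilyloxy)cyclopentane-1-carboxylate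
Conditions: Et3SiOTf, 2,6-lutidine, CH2Cl2, −78 → 0 °C
Reagents that add atoms: triethylsilyl trifluoromethanesulfonate, CC[Si](CC)(CC)OS(=O)(=O)C(F)(F)F
Why: Silylation with a silyl triflate caps the hindered tertiary C4 hydroxyl, so that the β-hydroxy ketone cannot open by retro-aldol reaction in the later basic and oxidative steps.

Step 6
Reactants: 12
Product: 13 methyl (1S,2S,3R)-2-[1-(tert-butyldimethylsilyloxy)ethenyl]-1-methyl-3-(propan-2-yl)-3-(triethylsilyloxy)cyclopentane-1-carboxylate
Conditions: tBuMe2SiOTf, Et3N, CH2Cl2, 0 °C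
Reagents that add atoms: tert-butyldimethylsilyl trifluoromethanesulfonate, CC(C)(C)[Si](C)(C)OS(=O)(=O)C(F)(F)F
Why: Soft enolisation of the methyl ketone (silyl triflate and amine) should give the terminal C6=C7 silyl enol ether, because the only other α-hydrogen sits on C5 between two fully substituted carbons and the ester has none.

Step 7
Reactants: 13
Product: 14 (1S,2S)-1-{(1S,2S,3R)-2-[1-(tert-butyldimethylsilyloxy)ethenyl]-1-methyl-3-(propan-2-yl)-3-(triethylsilyloxy)cyclopentyl}-2-methylcyclopropan-1-ol
Conditions: n-PrMgBr (4.5 equiv, slow addition), Ti(OiPr)4 (1.2 equiv), THF, 20 °C; aq. NH4Cl/KNaC4H4O6, 0 °C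
Reagents that add atoms: propylmagnesium bromide, CCC[Mg]Br
Why: Kulinkovich reaction: the propene–titanium complex formed from the Grignard reagent and the titanium alkoxide acts as a 1,2-dicarbanion toward the methyl ester (α-quaternary esters are expected to react, though more slowly) and gives the free cis-1,2-dialkyl cyclopropanol directly, while the silyl enol ether and the silyl ether are inert to Grignard reagents and to the neutral work-up; the configuration of the cyclopropane carbons is of no consequence.

Step 8
Reactants: 14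
Product: 15 4β-(triethylsilyloxy)-5α-daucane-6,10-dione
Conditions: slow addition of 14 to Mn(O2CC5H4N)3 (manganese tris(picolinate), trivalent manganese, 2.4 equiv), DMF (0.01 M), 0 °C → rt, Ar
Reagents that add atoms: none
Why: Proposed new method: the manganese complex exchanges a picolinate for the cyclopropanol oxygen and oxidises it by one electron, and the cyclopropyloxy radical opens by β-scission of the more substituted C10–C8 bond to the C10 ketone and the secondary C8 radical; the closest known chemistry is the generation of β-keto radicals from cyclopropanols with this reagent, their intermolecular addition to silyl enol ethers to give 1,5-diketones and their intramolecular 5-exo closure onto alkenes, of which the present ring closure is an untested variant. Ring B closes in the 7-endo-trig mode by attack of C8 on the unsubstituted terminus C7; a 6-exo closure would mean bonding to C6, which carries three non-hydrogen substituents, and would give a primary radical instead of the tertiary α-silyloxy radical. That radical is oxidised by a second equivalent of the oxidant and loses the silyl group to give the C6 ketone. The new C8 centre is under no firm control (a chair-like closure with the methyl equatorial should favour one epimer) and is erased in step 12, whereas C1, C4 and C5 are untouched and the trans ring fusion follows from the trans arms of 14. The step needs ring opening toward C8 and not C9, which radical stability secures, and cyclisation faster than hydrogen abstraction, oxidation or dimerisation of the C8 radical, which high dilution and the electron-rich 1,1-disubstituted acceptor should favour.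

Step 9
Reactants: 15
Product: 16 4β-hydroxy-5α-daucane-6,10-dione
Conditions: HF·pyridine, pyridine, THF, 0 °C → rt
Reagents that add atoms: none
Why: Fluoride-mediated desilylation under buffered, weakly acidic conditions frees the tertiary C4 hydroxyl without the base that would trigger retro-aldol opening or C5 epimerisation of the β-hydroxy ketone.

Step 10
Reactants: 16
Product: 17 4β,6α-dihydroxy-5α-daucan-10-one
Conditions: Me4NBH(OAc)3, MeCN/AcOH, −30 → 0 °C
Reagents that add atoms: none
Why: Evans–Saksena hydroxyl-directed reduction: the borohydride bound to the C4 oxygen delivers hydride intramolecularly to the β-positioned C6 carbonyl from the β face on which that oxygen sits, which sets the 6α carbinol (an external hydride would be expected to come from the α face instead), while the C10 ketone, which has no suitably placed hydroxyl and is not reduced by this mild reagent, survives.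

Step 11
Reactants: 17; 18 4-(tert-butyldimethylsilyloxy)benzoic acid
Product: 20 6α-[4-(tert-butyldimethylsilyloxy)benzoyloxy]-4β-hydroxy-5α-daucan-10-one, via mixed anhydride 19 (not isolated)
Conditions: 18, 2,4,6-Cl3C6H2COCl, Et3N, THF, rt; then 17, DMAP, toluene, rt → 40 °C
Reagents that add atoms: none
Why: Yamaguchi esterification acylates the secondary C6 hydroxyl through the less hindered carbonyl of the mixed anhydride, and the tertiary, heavily flanked C4 hydroxyl does not react.

Step 12
Reactants: 20
Product: 22 6α-[4-(tert-butyldimethylsilyloxy)benzoyloxy]-4β-(trimethylsilyloxy)-5α-dauc-8-en-10-one, via trimethylsilyl enol ether 21 (not isolated)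
Conditions: Me3SiOTf (3 equiv), Et3N, CH2Cl2, 0 °C; then Pd(OAc)2 (1.1 equiv), MeCN, rt → 40 °C
Reagents that add atoms: trimethylsilyl trifluoromethanesulfonate, C[Si](C)(C)OS(=O)(=O)C(F)(F)F
Why: Saegusa–Ito oxidation: C10 can enolise only toward C9 because C1 bears no hydrogen, and the palladium enolate at C9 can undergo β-hydride elimination only from C8, which installs the C8=C9 double bond and removes the uncontrolled C8 centre; the same silylation caps the C4 hydroxyl for the following steps.

Step 13
Reactants: 22
Product: 23 6α-[4-(tert-butyldimethylsilyloxy)benzoyloxy]-4β-(trimethylsilyloxy)-5α-dauc-8-en-10β-ol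
Conditions: NaBH4, CeCl3·7H2O, MeOH/THF, −78 °C
Reagents that add atoms: none
Why: Luche 1,2-reduction of the enone: hydride should add to C10 from the α face, anti to the pseudoaxial methyl on the adjacent quaternary C1, to give the 10β allylic alcohol.

Step 14
Reactants: 23; 24 angelic acid
Product: 26 10β-angeloyloxy-6α-[4-(tert-butyldimethylsilyloxy)benzoyloxy]-4β-(trimethylsilyloxy)-5α-dauc-8-ene, via angelic mixed anhydride 25 (not isolated)
Conditions: 24, 2,4,6-Cl3C6H2COCl, Et3N, toluene, rt; then 23, toluene, 80 °C
Reagents that add atoms: none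
Why: Yamaguchi-type acylation through the angelic 2,4,6-trichlorobenzoic mixed anhydride, run without a nucleophilic catalyst, is the established way to esterify hindered secondary alcohols with angelic acid while keeping the Z double bond from isomerising to the tiglate.

Step 15
Reactants: 26
Product: 27 10β-angeloyloxy-4β-hydroxy-6α-(4-hydroxybenzoyloxy)-5α-dauc-8-ene (CNP0273650.10)
Conditions: Bu4NF, AcOH, THF, 0 °C
Reagents that add atoms: none
Why: Buffered fluoride desilylation cleaves the aryl silyl ether and the tertiary trimethylsilyl ether at low temperature without touching the allylic angelate or the benzoate and without base-induced isomerisation of the angelate.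

**Compound list**

1 | 3-methylcyclopent-2-en-1-one | CC1=CC(=O)CC1 | starting material
2 | furan | c1ccoc1 | starting material
3 | acetaldehyde | CC=O | starting material
4 | 2-furyllithium | [Li]c1ccco1 | intermediate
5 | dimethyl(furan-2-yl)aluminium | C[Al](C)c1ccco1 | intermediate
6 | dimethylaluminium enolate of (S)-3-(furan-2-yl)-3-methylcyclopentanone (enolised toward C5) | C[Al](C)OC1=C[C@](C)(CC1)c2ccco2 | intermediate
7 | (2S,3S)-3-(furan-2-yl)-2-(1-hydroxyethyl)-3-methylcyclopentan-1-one (carbinol epimers) | CC(O)[C@@H]1[C@](C)(CCC1=O)c2ccco2 | intermediate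
8 | (1S,2S)-2-(1-hydroxyethyl)-1-methyl-3-oxocyclopentane-1-carboxylic acid | CC(O)[C@@H]1[C@](C)(CCC1=O)C(=O)O | intermediate
9 | methyl (1S,2S)-2-(1-hydroxyethyl)-1-methyl-3-oxocyclopentane-1-carboxylate | CC(O)[C@@H]1[C@](C)(CCC1=O)C(=O)OC | intermediate
10 | methyl (1S,2S,3R)-3-hydroxy-2-(1-hydroxyethyl)-1-methyl-3-(propan-2-yl)cyclopentane-1-carboxylate | CC(O)[C@@H]1[C@](C)(CC[C@@]1(O)C(C)C)C(=O)OC | intermediate
11 | methyl (1S,2R,3R)-2-acetyl-3-hydroxy-1-methyl-3-(propan-2-yl)cyclopentane-1-carboxylate | CC(=O)[C@@H]1[C@](C)(CC[C@@]1(O)C(C)C)C(=O)OC | intermediate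
12 | methyl (1S,2R,3R)-2-acetyl-1-methyl-3-(propan-2-yl)-3-(triethylsilyloxy)cyclopentane-1-carboxylate | CC(=O)[C@@H]1[C@](C)(CC[C@@]1(O[Si](CC)(CC)CC)C(C)C)C(=O)OC | intermediate
13 | methyl (1S,2S,3R)-2-[1-(tert-butyldimethylsilyloxy)ethenyl]-1-methyl-3-(propan-2-yl)-3-(triethylsilyloxy)cyclopentane-1-carboxylate | C=C(O[Si](C)(C)C(C)(C)C)[C@@H]1[C@](C)(CC[C@@]1(O[Si](CC)(CC)CC)C(C)C)C(=O)OC | intermediate
14 | (1S,2S)-1-{(1S,2S,3R)-2-[1-(tert-butyldimethylsilyloxy)ethenyl]-1-methyl-3-(propan-2-yl)-3-(triethylsilyloxy)cyclopentyl}-2-methylcyclopropan-1-ol (cis-1,2-dialkyl cyclopropanol; the (1R,2R)-cyclopropane isomer is expected alongside) | C=C(O[Si](C)(C)C(C)(C)C)[C@@H]1[C@](C)(CC[C@@]1(O[Si](CC)(CC)CC)C(C)C)[C@]2(O)C[C@@H]2C | intermediate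
15 | 4β-(triethylsilyloxy)-5α-daucane-6,10-dione (8β-methyl drawn) | O=C1C[C@@H](C)CC(=O)[C@@H]2[C@]1(C)CC[C@@]2(O[Si](CC)(CC)CC)C(C)C | intermediate
16 | 4β-hydroxy-5α-daucane-6,10-dione | O=C1C[C@@H](C)CC(=O)[C@@H]2[C@]1(C)CC[C@@]2(O)C(C)C | intermediate
17 | 4β,6α-dihydroxy-5α-daucan-10-one | O=C1C[C@@H](C)C[C@H](O)[C@@H]2[C@]1(C)CC[C@@]2(O)C(C)C | intermediate
18 | 4-(tert-butyldimethylsilyloxy)benzoic acid | CC(C)(C)[Si](C)(C)Oc1ccc(cc1)C(O)=O | starting material
19 | 4-(tert-butyldimethylsilyloxy)benzoic 2,4,6-trichlorobenzoic anhydride | CC(C)(C)[Si](C)(C)Oc1ccc(cc1)C(=O)OC(=O)c2c(Cl)cc(Cl)cc2Cl | intermediate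
20 | 6α-[4-(tert-butyldimethylsilyloxy)benzoyloxy]-4β-hydroxy-5α-daucan-10-one | O=C1C[C@@H](C)C[C@H](OC(=O)c3ccc(O[Si](C)(C)C(C)(C)C)cc3)[C@@H]2[C@]1(C)CC[C@@]2(O)C(C)C | intermediate
21 | 6α-[4-(tert-butyldimethylsilyloxy)benzoyloxy]-4β,10-bis(trimethylsilyloxy)-5α-dauc-9-ene | C[Si](C)(C)OC1=C[C@@H](C)C[C@H](OC(=O)c3ccc(O[Si](C)(C)C(C)(C)C)cc3)[C@@H]2[C@]1(C)CC[C@@]2(O[Si](C)(C)C)C(C)C | intermediate
22 | 6α-[4-(tert-butyldimethylsilyloxy)benzoyloxy]-4β-(trimethylsilyloxy)-5α-dauc-8-en-10-one | O=C1C=C(C)C[C@H](OC(=O)c3ccc(O[Si](C)(C)C(C)(C)C)cc3)[C@@H]2[C@]1(C)CC[C@@]2(O[Si](C)(C)C)C(C)C | intermediate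
23 | 6α-[4-(tert-butyldimethylsilyloxy)benzoyloxy]-4β-(trimethylsilyloxy)-5α-dauc-8-en-10β-ol | O[C@H]1C=C(C)C[C@H](OC(=O)c3ccc(O[Si](C)(C)C(C)(C)C)cc3)[C@@H]2[C@]1(C)CC[C@@]2(O[Si](C)(C)C)C(C)C | intermediate
24 | angelic acid, (Z)-2-methylbut-2-enoic acid | C/C=C(/C)C(O)=O | starting material
25 | angelic 2,4,6-trichlorobenzoic anhydride | C/C=C(/C)C(=O)OC(=O)c1c(Cl)cc(Cl)cc1Cl | intermediate
26 | 10β-angeloyloxy-6α-[4-(tert-butyldimethylsilyloxy)benzoyloxy]-4β-(trimethylsilyloxy)-5α-dauc-8-ene | C/C=C(/C)C(=O)O[C@H]1C=C(C)C[C@H](OC(=O)c3ccc(O[Si](C)(C)C(C)(C)C)cc3)[C@@H]2[C@]1(C)CC[C@@]2(O[Si](C)(C)C)C(C)C | intermediate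
27 | 10β-angeloyloxy-4β-hydroxy-6α-(4-hydroxybenzoyloxy)-5α-dauc-8-ene (CNP0273650.10) | C/C=C(/C)C(=O)O[C@H]1C=C(C)C[C@H](OC(=O)c2ccc(O)cc2)[C@@H]2[C@]1(C)CC[C@@]2(O)C(C)C | target

**Step count**

Total: 15 steps. Longest linear sequence: 15 steps (1 → 27).

**Steps most likely to fail**

1. Step 8 (Proposed new method). The C8 radical may be lost by hydrogen abstraction, by oxidation to the enone or by dimerisation before the slow 7-endo closure, or it may close in another mode. The fallback uses known reactions only; it sets out from 12 and comes back at 15. Ketone 12 is deprotonated at C7 with LiN(iPr)2 (THF, −78 °C) and added to methyl (E)-but-2-enoate in a Michael addition. This should give the keto diester methyl (1S,2R,3R)-2-(5-methoxy-3-methyl-5-oxopentanoyl)-1-methyl-3-(propan-2-yl)-3-(triethylsilyloxy)cyclopentane-1-carboxylate F1. Dieckmann condensation of the chain ester enolate (C9) onto the C10 ester (KOtBu, THF, high dilution) should close ring B as methyl 6,10-dioxo-4β-(triethylsilyloxy)-5α-daucane-9-carboxylate F2. Krapcho decarboxylation (LiCl, wet DMSO, 130 °C) should then give 15. Because this sequence leaves the main route before the hydroxycyclopropanation, it also stands in if step 7, the next most exposed step, fails on the hindered ester.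

2. Step 1. Enantiofacial control in the transfer of the heteroaryl group may be poor, methyl may transfer in its place, or the aldol trapping may show too little facial bias. The fallback sets out from 1 and comes back at 8. The C10 carbon is brought in as a 1-(trimethylsilyl)ethenyl group, a bulkier alkenyl nucleophile of a type established for β-substituted cyclic enones. Hydroalumination of ethynyltrimethylsilane with iBu2AlH gives bis(2-methylpropyl)[1-(trimethylsilyl)ethenyl]aluminium F3, which is added to 1 under copper–N-heterocyclic carbene catalysis (Cu(OTf)2, chiral imidazolinium salt, THF). Trapping of the enolate with 3 should give (2S,3S)-2-(1-hydroxyethyl)-3-methyl-3-[1-(trimethylsilyl)ethenyl]cyclopentan-1-one F4. Brief protodesilylation (CF3CO2H, CH2Cl2, 0 °C) should give (2S,3R)-3-ethenyl-2-(1-hydroxyethyl)-3-methylcyclopentan-1-one F5. Ozonolysis (O3, CH2Cl2, −78 °C; Me2S) should give (1S,2S)-2-(1-hydroxyethyl)-1-methyl-3-oxocyclopentane-1-carbaldehyde F6. Pinnick oxidation (NaClO2, NaH2PO4, 2-methylbut-2-ene, tBuOH/H2O) should give acid 8, which is methylated as in step 2.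

3. Step 14. Acylation of the neopentyl-type allylic C10 hydroxyl may be too slow at a temperature that still avoids isomerisation of the angelate to the tiglate or ionisation of the allylic alcohol. The fallback sets out from 23 and comes back at 26; it builds the Z double bond on the molecule instead of transferring it. Alcohol 23 is esterified with 2-[bis(2,2,2-trifluoroethoxy)phosphoryl]propanoic acid (DCC, DMAP, CH2Cl2, 0 °C → rt) to give the 10β-{2-[bis(2,2,2-trifluoroethoxy)phosphoryl]propanoyloxy} derivative of 23, F7. Still–Gennari olefination (KN(SiMe3)2, 18-crown-6, THF, −78 °C; then 3) should give the Z-configured 2-methylbut-2-enoate 26.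

**Further compounds**

F1 | step 8 | methyl (1S,2R,3R)-2-(5-methoxy-3-methyl-5-oxopentanoyl)-1-methyl-3-(propan-2-yl)-3-(triethylsilyloxy)cyclopentane-1-carboxylate | COC(=O)CC(C)CC(=O)[C@@H]1[C@](C)(CC[C@@]1(O[Si](CC)(CC)CC)C(C)C)C(=O)OC
F2 | step 8 | methyl 6,10-dioxo-4β-(triethylsilyloxy)-5α-daucane-9-carboxylate | COC(=O)C1C(C)CC(=O)[C@@H]2[C@](C)(CC[C@@]2(O[Si](CC)(CC)CC)C(C)C)C1=O
F3 | step 1 | bis(2-methylpropyl)[1-(trimethylsilyl)ethenyl]aluminium | CC(C)C[Al](CC(C)C)C(=C)[Si](C)(C)C
F4 | step 1 | (2S,3S)-2-(1-hydroxyethyl)-3-methyl-3-[1-(trimethylsilyl)ethenyl]cyclopentan-1-one | CC(O)[C@@H]1[C@](C)(CCC1=O)C(=C)[Si](C)(C)C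
F5 | step 1 | (2S,3R)-3-ethenyl-2-(1-hydroxyethyl)-3-methylcyclopentan-1-one | CC(O)[C@@H]1[C@](C)(CCC1=O)C=C
F6 | step 1 | (1S,2S)-2-(1-hydroxyethyl)-1-methyl-3-oxocyclopentane-1-carbaldehyde | CC(O)[C@@H]1[C@](C)(CCC1=O)C=O
F7 | step 14 | 10β-{2-[bis(2,2,2-trifluoroethoxy)phosphoryl]propanoyloxy}-6α-[4-(tert-butyldimethylsilyloxy)benzoyloxy]-4β-(trimethylsilyloxy)-5α-dauc-8-ene | CC(C(=O)O[C@H]1C=C(C)C[C@H](OC(=O)c3ccc(O[Si](C)(C)C(C)(C)C)cc3)[C@@H]2[C@]1(C)CC[C@@]2(O[Si](C)(C)C)C(C)C)P(=O)(OCC(F)(F)F)OCC(F)(F)F
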